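Hold one sum fixed in the green flask: G made plus Z left in any form equals the Z charged, 50.0% of the J charged, one Z for each G.

| flask | J | Z | L | remark |
|---|---|---|---|---|
| green | 0.10 M | 0.050 M | 50 µM | the very flask that is asked about, followed so far |
| flask | 0.10 M | 0.0500 M | 50 µM |  |

green run (percent of the J charged)

| time / d | G / % | J / % |
|---|---|---|
| 0.625 | 29.7 | 57.0 |
| 1.25 | 47.8 | 20.5 |
| 1.67 | 49.5 | 3.2 |
| 2.50 | 50.5 | 0 |
| 3.00 | 50.6 | 0.3 |
| 4.00 | 50.5 | 0 |

(standard deviation of a reading: 0.5 percentage points)

- as a solid, counted per litre of solution: J
- the analysis behind the earlier runs scatters by 0.5 percentage points, standard deviation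
- at the start none of J is in solution
- what has only dissolved of J counts as not reacted
- no earlier run changes the charge of L; that part of a forecast is a guess
- no earlier run changes the charge of Z; that part of a forecast is a guess

- factor on the rate of making G when 20% of the J are converted (what has only dissolved counts as not reacted) if Z is charged twice over
- factor on the rate when 20% of the J are converted (what has only dissolved counts as not reacted) if L is charged at 250 µM instead

Keep the ledger of Z, the limiting reagent, in the green flask. By 0.625 d the G reading debits 59.4% of the Z charged, and by 1.25 d it debits 95.6%. At 2.50 d the G reading of 50.5% closes the books against the charge, within the scatter of 0.5 percentage points. The asked point, 20% converted, debits 40.0% of the Z charged and leaves 60.0% on hand.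

Now replace each curve by its mean over the first interval. As fractions of the J charged, solid J leaves at 0.688 d⁻¹ and G forms at 0.475 d⁻¹. Their ratio, 1.45, a reading that carries the scatter of the analysis, is the headroom: solid lost per G made, the factor between the pace of G and the supply feeding it. Check the mean: at that pace 20% falls at 0.421 d, inside the interval, while the supply drops to 0.584 d⁻¹ over the next interval, 15.1% lower. Read the headroom to that accuracy.

My reckoning is a bracket, an estimate and no bound: I expect both factors between one and the headroom, with no run to rank them. The forecast gives points, 1.3 for twice the Z and 1.4 for 250 µM of L, inside that bracket, on the ground that extra Z or L “can only push the rate towards that ceiling”.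

The flask gives 1.18 for twice the Z and 1.26 for 250 µM of L, so the forecast stands within its margins.

    X + L ⇌ D (K = 19.0 M⁻¹, k = 14000 M⁻¹ h⁻¹)
    Z + D ⇌ Q (K = 48.0 M⁻¹, k = 18000 M⁻¹ h⁻¹)
    Q → L + G (k = 2500 h⁻¹)
    J ⇌ X, rate k4*(cs4 - [X]) while solid is left; crystals form when [X] > cs4 (solubility = 0.0940 M, k = 0.0330 h⁻¹)
    X + L → E (k = 0.570 M⁻¹ h⁻¹)

At 0.743 d in the green flask, X is made 1.46 times as fast as it is used up, each step taken net, and at 0.800 d X stands at 15.7% of the J charged. The flask with twice the Z takes up 40.7% of the headroom above one, and reaches 20% in 0.877 times the time of the green flask.

(The runs are calculated on assumed constants; the scatter is artificial.)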